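70.0% of the substrate charged: that was the partner ceiling, the charge of partner divided by the charge of substrate, and the upper bound on target plus isomer of the product in alder. Partner went in at 0.0350 M against 0.050 M of substrate, so it was the limiting reagent, and I kept its ledger in percent of the substrate charged.

| flask | substrate | partner | remark | time |
|---|---|---|---|---|
| theta | 0.050 M | 0.035 M | run made earlier |  |
| alpha | 0.025 M | 0.035 M | run made earlier |  |
| alder | 0.050 M | 0.0350 M | everything together at the start | 15 h |
| oak | 0.050 M (fed, over 10 h) | 0.0350 M | all else is in the flask from the start; the feed brings no volume worth counting | 15 h |
| elm | 0.050 M | 0.0350 M (fed, over 10 h) | all else is in the flask from the start; the feed brings no volume worth counting | 15 h |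

- theta (time / h: target / %, isomer of the product / %): 0.667: 0, 0; 1.50: 1, 1; 4.00: 4, 4; 10.0: 20, 9
- alpha (time / h: target / %, isomer of the product / %): 0.250: 0, 0; 0.500: 0, 0; 1.33: 3, 0; 3.00: 3, 2

(readings scatter by 1.5 percentage points)

- which flask leads in share of target in target plus isomer of the product ("all alike" within 1.5 percentage points) (alder / oak / elm / all alike)
- share of target in target plus isomer of the product at the end, alder
- share of target in target plus isomer of the product at the end, oak
- share of target in target plus isomer of the product at the end, elm

- what is said of target includes crystals
- crystals is a solid; its amount is given per volume of the solution
- steps under discussion: substrate -> intermediate; partner + intermediate -> target; crystals <-> target; target <-> isomer of the product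

By the steps under discussion, each unit of partner that reacted met one intermediate and made one target. The entries were therefore unused partner, dissolved target, crystals and isomer of the product. The used entries together had to equal the ceiling times the fraction of partner used.

The theta run had alder's charges, and at 10.0 h it read 20% target, crystals included, and 9% isomer. As a reading, that put 41.4% of the partner into those entries. Carrying that pace to 15 h, I reckoned 62.1% of the partner used, so 43.5% entered. With the isomer held at its reading, my share for alder was 79.3%.

The forecast gave 78% for alder, not my figure, with 65% for oak and 76% for elm, and put alder first: “Since the share grows with total product above the fixed cap, alder leads, narrowly.”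

The flasks gave 82.7% for alder, 73.4% for oak and 80.4% for elm, so alder led.

    substrate → intermediate (k = 0.00130 /min)
    partner + intermediate → target (k = 0.0680 /M/min)
    crystals ⇌ target, rate k3*(cs3 - [target]) while solid is left; crystals form when [target] > cs3 (solubility = 3.00 mM, k = 0.0160 /min)
    target ⇌ isomer of the product (K = 0.740, k = 0.0370 /min)

At 15 h, alder had 48% of its partner left, so the ledger entered 36.4%; the flask held 30.3% target and 6.32% isomer. The relaxation half-life of dissolved target and isomer in alder was 0.133 h, short against 15 h. A neighbour of alder charged with 0.0088 M of partner had a ceiling of 17.6%. With 33.5% of its partner left at 15.0 h, its ledger entered 11.7%; it held 6.97% target and 4.74% isomer, a share of 59.5%.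

The readings are calculated with made-up constants, and the scatter is random.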